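**Retrosynthetic overview**

1. Feature: in ring A (C1–C5, C10) the C3 ketone is flanked by C4, which carries the exocyclic C18 methylene, and by the ring-fusion carbon C5, which carries the C19 methyl cis to H10. A C4=C5 enone with H at C10 can therefore take up C19 at its β-carbon and C18 at its α-carbon in one enolate relay.
2. Late stage: C15 acid ⇐ tert-butyl ester; C1=C2(OH) diosphenol ⇐ α-hydroxylation and oxidation at C2; C5–C19 and C4–C18 ⇐ Me2CuLi / Eschenmoser's salt on the 10-H Δ4-3-ketone 20.
3. 20 ⇐ acetylation and C13=C14 olefination of hydroxy enone methyl ketone 16 ⇐ Birch reduction and acid hydrolysis of anisole 13, with C10 set by equilibration.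
4. 13 ⇐ C8 methyl by OH-directed hydrogenation, C7 carbinol by CBS reduction of the 7-keto-8(17)-ene, C17 by Wittig methylenation, C9 by methylation then asymmetric phase-transfer alkylation of 6-methoxy-2-tetralone.
5. Rings: none is built. Ring B is the saturated ring of the tetralone and is elaborated first; ring A is its anisole ring, unveiled as the enone by Birch reduction before the key step.

Key step: step 12

Remark on numbering: clerodane numbering is used throughout. Tetralone C1 = C9, C2 = C8, C3 = C7, C4 = C6; the anisole ring is ring A with OMe on C3. C17 is on C8, C18 on C4, C19 on C5, C20 (methyl) and the C11–C16 chain on C9. α is the face of the C9 methyl, β the face of the C9 side chain.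

Remark on protecting groups: the C7 oxygen is carried through the key step as the acetate of the target (not as a silyl ether), so no protecting-group exchange is needed on the sensitive diosphenol.

Assumption: the usual facial models hold for the two catalyst-controlled steps (cinchonidinium salt gives 9R in step 2; (R)-CBS gives 7S in step 6); otherwise the pseudoenantiomeric or enantiomeric catalyst is used.

**Route**

Step 1
Reactants: 1 6-methoxy-2-tetralone; 2 iodomethane
Product: 5 rac-6-methoxy-1-methyl-2-tetralone, via pyrrolidine enamine 3 (not isolated), via methylated iminium iodide 4 (not isolated)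
Conditions: pyrrolidine, PhMe, reflux (Dean–Stark); MeI, MeCN, reflux; aq. NaOAc, 60 °C
Reagents that add atoms: iodomethane (CI)
Why: Stork enamine alkylation, in which the 2-tetralone enamine forms toward the benzylic carbon (C9) and is C-methylated once only, avoiding the dialkylation of direct enolate methylation; the new centre is racemic and is reset in step 2.

Step 2
Reactants: 5 rac-6-methoxy-1-methyl-2-tetralone; 6 2-(2-bromoethyl)-2-methyl-1,3-dioxolane
Product: 7 (R)-6-methoxy-1-methyl-1-[2-(2-methyl-1,3-dioxolan-2-yl)ethyl]-2-tetralone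
Conditions: N-[4-(trifluoromethyl)benzyl]cinchonidinium bromide (10 mol%), 50% aq. NaOH, PhMe, 0–15 °C, Ar
Reagents that add atoms: 2-(2-bromoethyl)-2-methyl-1,3-dioxolane (CC1(CCBr)OCCO1)
Why: Asymmetric phase-transfer alkylation, in which the planar benzylic enolate of 5 is ion-paired with the chiral cinchona cation so that the primary bromide enters from the unshielded face and creates the quaternary C9 centre (C9–C11 bond); enantiomeric purity can be raised by recrystallising a later solid such as 13.

Step 3
Reactants: 7 (R)-alkylated tetralone; 8 methyltriphenylphosphonium bromide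
Product: 9 8(17)-methylene tetralin
Conditions: KOtBu, PhMe, 0 → 80 °C
Reagents that add atoms: methyltriphenylphosphonium bromide (C[P+](c1ccccc1)(c1ccccc1)c1ccccc1.[Br-])
Why: Wittig methylenation with the non-stabilised ylide under hot, salt-free conditions suited to a ketone next to a quaternary carbon; C9 cannot epimerise and the dioxolane is inert to base.

Step 4
Reactants: 9 8(17)-methylene tetralin
Product: 10 7-hydroxy-8(17)-methylene tetralin (both C7 epimers)
Conditions: SeO2 (0.5 equiv), t-BuOOH (3 equiv), CH2Cl2, rt
Reagents that add atoms: selenium dioxide (O=[Se]=O); tert-butyl hydroperoxide (CC(C)(C)OO)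
Why: Selenium dioxide allylic hydroxylation (ene reaction then [2,3]-sigmatropic shift), regiochemically unambiguous because C7 holds the only allylic hydrogens (C9 is quaternary) and the exocyclic alkene is regenerated; the C7 epimers converge in step 5.

Step 5
Reactants: 10 7-hydroxy-8(17)-methylene tetralin
Product: 11 7-oxo-8(17)-methylene tetralin
Conditions: Dess–Martin periodinane, pyridine, CH2Cl2, 0 °C → rt
Reagents that add atoms: none
Why: Dess–Martin oxidation under buffered, non-basic conditions brings both C7 epimers to one cross-conjugated enone without enolising the benzylic C6 position or opening the ketal.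

Step 6
Reactants: 11 7-oxo-8(17)-methylene tetralin
Product: 12 (7S)-7β-hydroxy-8(17)-methylene tetralin
Conditions: (R)-2-methyl-CBS-oxazaborolidine (0.3 equiv), BH3·SMe2, THF, −30 °C; MeOH
Reagents that add atoms: none
Why: Corey–Bakshi–Shibata reduction under catalyst control, with the sp2 C8 side as the large and the C6 methylene as the small substituent, so that the (R)-catalyst should give the 7S alcohol (OH cis to the C9 side chain); the remote quaternary C9 exerts little bias of its own.

Step 7
Reactants: 12 (7S)-7β-hydroxy-8(17)-methylene tetralin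
Product: 13 7β-hydroxy-8α-methyl tetralin
Conditions: [Ir(cod)(PCy3)(py)]PF6 (5 mol%), H2 (1 atm), CH2Cl2, rt
Reagents that add atoms: none
Why: Hydroxyl-directed hydrogenation, in which iridium bound to the C7 hydroxyl delivers hydrogen to the same face of C8=C17, so H8 ends cis to the oxygen and the new C17 methyl trans to it (8S, cis to the C9 methyl); the arene and ketal are untouched.

Step 8
Reactants: 13 7β-hydroxy-8α-methyl tetralin
Product: 14 3-methoxy-2,5(10)-diene
Conditions: Li, NH3(l), THF, t-BuOH, −78 → −33 °C; NH4Cl
Reagents that add atoms: none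
Why: Birch reduction of the anisole ring, which leaves the methoxy-bearing and the two alkylated ring carbons sp2 (C2=C3 enol ether, C5=C10 alkene) while the C7 alkoxide, the ketal and the sp3 stereocentres are inert.

Step 9
Reactants: 14 3-methoxy-2,5(10)-diene
Product: 16 7β-hydroxy-10β-H 4-en-3-one methyl ketone, via β,γ-enone ketal 15 (not isolated)
Conditions: 2 M aq. HCl, THF, rt
Reagents that add atoms: water (O)
Why: Acid hydrolysis of the enol ether and the dioxolane with isomerisation of the β,γ-enone into conjugation through the 3,5(10)-dienol, where C10 is protonated reversibly and should settle as the epimer whose ring B chair has only the C9 methyl axial (H10 trans to C20); the equatorial C7 hydroxyl is poorly aligned for vinylogous dehydration under these mild conditions.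

Step 10
Reactants: 16 hydroxy enone methyl ketone; 17 tert-butyl diethylphosphonoacetate
Product: 18 hydroxy enone (E)-enoate
Conditions: 17 (3 equiv), NaH (2.8 equiv), THF, 0 °C → rt; aq. NH4Cl
Reagents that add atoms: tert-butyl diethylphosphonoacetate (CCOP(=O)(CC(=O)OC(C)(C)C)OCC)
Why: Horner–Wadsworth–Emmons olefination, in which the stabilised phosphonate anion (no excess hydride, too weakly basic to enolise the ketones or deprotonate the alcohol) should react at the unhindered saturated methyl ketone in preference to the conjugated β,β-disubstituted C3 carbonyl and give mainly the E-trisubstituted enoate, the minor Z isomer being removed by chromatography.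

Step 11
Reactants: 18 hydroxy enone (E)-enoate; 19 acetic anhydride
Product: 20 7β-acetoxy 10-H Δ4-3-ketone
Conditions: Ac2O, pyridine, DMAP (cat.), CH2Cl2, 0 °C → rt
Reagents that add atoms: acetic anhydride (CC(=O)OC(C)=O)
Why: DMAP-catalysed acylation of the equatorial secondary alcohol under non-enolising conditions, so the acetate is installed without vinylogous elimination and no stereocentre is touched.

Step 12
Reactants: 20 7β-acetoxy 10-H Δ4-3-ketone; 21 lithium dimethylcuprate; 22 Eschenmoser's salt
Product: 26 cis-fused 5β-methyl-4(18)-methylene-3-ketone, via lithium enolate 23 (not isolated), via Mannich base 24 (not isolated), via methiodide 25 (not isolated)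
Conditions: Me2CuLi (from CuI, 2 MeLi), Et2O, −20 → 0 °C; CH2=NMe2+ I−, THF, −40 °C → rt; extractive work-up; MeI, CH2Cl2/MeOH, rt; aq. NaHCO3, rt
Reagents that add atoms: lithium dimethylcuprate ([Li+].C[Cu-]C); Eschenmoser's salt (C[N+](C)=C.[I-])
Why: Me2CuLi forms a π-complex with the C4=C5 enone and transfers methyl to C5 through a β-cuprio(III) enolate, leaving the regiodefined C3–C4 lithium enolate 23, which attacks the iminium carbon of 22 at C4 (Mannich reaction) to give 24; N-methylation to 25 and E1cB loss of trimethylamine then unveil the C4=C18 methylene. The closest known reaction type is cuprate conjugate addition to 10-H Δ4-3-keto octalins with capture of the enolate by Eschenmoser's salt and Hofmann-type elimination, a tandem β-methylation/α-methylenation. No ring is closed; the step forms the two C–C bonds C5–C19 and C4–C18. The one lasting new stereocentre, C5, is substrate-controlled: octalones of this type add cuprates to give the cis-fused decalin (methyl entering on the H10 face), and here the axial C20 methyl on C9, which is 1,3-syn-axial to the α face of C5, blocks the alternative approach; the C4 centre of 24 is erased in the elimination. The step needs β-face selectivity at C5, 1,4-addition to the enone in preference to the β,β-disubstituted enoate and the acetate (a Gilman reagent at or below 0 °C without silyl activation should discriminate), and C-alkylation at C4 without enolate equilibration to C2 (secured by aprotic generation of the enolate and the high electrophilicity of the iminium salt).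

Step 13
Reactants: 26 cis-fused 5β-methyl-4(18)-methylene-3-ketone
Product: 27 trimethylsilyl 2,4(18)-dienol ether
Conditions: LiHMDS (1.1 equiv), TMSCl, THF, −78 °C (in situ quench); Et3N, pentane, filtration
Reagents that add atoms: chlorotrimethylsilane (C[Si](C)(C)Cl)
Why: Kinetic enolisation with O-silylation, in which C2 is the only enolisable position next to C3 (C4 is sp2, C5 quaternary), the ketone is far more acidic than the acetate or the enoate γ-positions, and the in situ silyl quench prevents the enolate from adding to the exocyclic enone of another molecule.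

Step 14
Reactants: 27 trimethylsilyl 2,4(18)-dienol ether
Product: 30 2-hydroxy-4(18)-methylene-3-ketone (C2 epimers), via silyloxy epoxide 28 (not isolated), via 2-silyloxy ketone 29 (not isolated)
Conditions: mCPBA, NaHCO3, CH2Cl2, −20 °C; aq. citric acid, THF, rt
Reagents that add atoms: meta-chloroperoxybenzoic acid (O=C(OO)c1cccc(Cl)c1)
Why: Rubottom oxidation, in which the electron-rich C2=C3 silyl enol ether is epoxidised in preference to the electron-poor exocyclic methylene and the enoate, the epoxide opens with 1,4-silyl shift and mild acid frees the α′-hydroxy enone; the C2 configuration is irrelevant because it is removed in step 15.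

Step 15
Reactants: 30 2-hydroxy-4(18)-methylene-3-ketone
Product: 32 diosphenol tert-butyl ester, via 2,3-diketone 31 (not isolated)
Conditions: Dess–Martin periodinane, pyridine, CH2Cl2, 0 °C → rt
Reagents that add atoms: none
Why: Dess–Martin oxidation of the α-ketol to the 2,3-diketone, which can enolise only toward C1 (C4 bears no hydrogen) and should therefore rest as the hydrogen-bonded C1=C2(OH)–C3=O diosphenol.

Step 16
Reactants: 32 diosphenol tert-butyl ester
Product: 33 CNP0192653.1 (target acid)
Conditions: TFA/CH2Cl2 (1:4), 0 °C → rt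
Reagents that add atoms: none
Why: Acidolysis of the tert-butyl ester (alkyl–oxygen cleavage with loss of isobutene) in the absence of base or nucleophile, so the secondary acetate, the exocyclic enone and the diosphenol should persist and no stereocentre is touched.

**Compound list**

1 | 6-methoxy-2-tetralone (6-methoxy-3,4-dihydronaphthalen-2(1H)-one) | COc1ccc2c(c1)CCC(=O)C2 | starting material
2 | iodomethane | CI | starting material
3 | 1-(6-methoxy-3,4-dihydronaphthalen-2-yl)pyrrolidine (enamine) | COc1ccc2c(c1)CCC(N1CCCC1)=C2 | intermediate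
4 | 1-(6-methoxy-1-methyl-3,4-dihydronaphthalen-2(1H)-ylidene)pyrrolidinium iodide (racemic) | COc1ccc2c(c1)CCC(=[N+]1CCCC1)C2C.[I-] | intermediate
5 | rac-6-methoxy-1-methyl-3,4-dihydronaphthalen-2(1H)-one | COc1ccc2c(c1)CCC(=O)C2C | intermediate
6 | 2-(2-bromoethyl)-2-methyl-1,3-dioxolane | CC1(CCBr)OCCO1 | starting material
7 | (R)-6-methoxy-1-methyl-1-[2-(2-methyl-1,3-dioxolan-2-yl)ethyl]-3,4-dihydronaphthalen-2(1H)-one (quaternary C9, 9α-Me) | COc1ccc2c(c1)CCC(=O)[C@]2(C)CCC1(C)OCCO1 | intermediate
8 | methyltriphenylphosphonium bromide | C[P+](c1ccccc1)(c1ccccc1)c1ccccc1.[Br-] | starting material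
9 | 8(17)-methylene tetralin: 7 with the C8 carbonyl replaced by C=CH2, C9 unchanged | COc1ccc2c(c1)CCC(=C)[C@]2(C)CCC1(C)OCCO1 | intermediate
10 | 7-hydroxy-8(17)-methylene tetralin: 9 with OH on C7, both C7 epimers | COc1ccc2c(c1)CC(O)C(=C)[C@]2(C)CCC1(C)OCCO1 | intermediate
11 | 7-oxo-8(17)-methylene tetralin (cross-conjugated enone C7=O, C8=C17H2) | COc1ccc2c(c1)CC(=O)C(=C)[C@]2(C)CCC1(C)OCCO1 | intermediate
12 | (7S)-7β-hydroxy-8(17)-methylene tetralin (OH cis to the C9 side chain) | COc1ccc2c(c1)C[C@H](O)C(=C)[C@]2(C)CCC1(C)OCCO1 | intermediate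
13 | (7S,8S)-7β-hydroxy-8α-methyl tetralin (8-Me cis to 9-Me, OH trans to 8-Me, ketal side chain on C9) | COc1ccc2c(c1)C[C@H](O)[C@@H](C)[C@]2(C)CCC1(C)OCCO1 | intermediate
14 | 3-methoxy-2,5(10)-diene from 13 (enol ether C2=C3, alkene C5=C10; 7β-OH, 8α-Me, 9α-Me, ketal side chain) | COC1=CCC2=C(C1)C[C@H](O)[C@@H](C)[C@]2(C)CCC1(C)OCCO1 | intermediate
15 | 5(10)-en-3-one (β,γ-enone) with intact dioxolane, ring B as in 14 | O=C1CCC2=C(C1)C[C@H](O)[C@@H](C)[C@]2(C)CCC1(C)OCCO1 | intermediate
16 | (4aS,5R,6S,7S)-7-hydroxy-5,6-dimethyl-5-(3-oxobutyl)-4,4a,5,6,7,8-hexahydronaphthalen-2(3H)-one (7β-OH, 8α-Me, 9α-Me, 10β-H Δ4-3-ketone) | O=C1CC[C@@H]2[C@@](C)(CCC(C)=O)[C@H](C)[C@@H](O)CC2=C1 | intermediate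
17 | tert-butyl diethylphosphonoacetate | CCOP(=O)(CC(=O)OC(C)(C)C)OCC | starting material
18 | 16 with the side-chain ketone converted into the (E)-C13(CH3)=C14H–CO2tBu enoate (7β-OH, 10β-H Δ4-3-ketone) | O=C1CC[C@@H]2[C@@](C)(CC/C(C)=C/C(=O)OC(C)(C)C)[C@H](C)[C@@H](O)CC2=C1 | intermediate
19 | acetic anhydride | CC(=O)OC(C)=O | starting material
20 | 7β-acetate of 18, (7S,8S,9R,10S) 10-H Δ4-3-ketone (key-step precursor) | O=C1CC[C@@H]2[C@@](C)(CC/C(C)=C/C(=O)OC(C)(C)C)[C@H](C)[C@@H](OC(C)=O)CC2=C1 | intermediate
21 | lithium dimethylcuprate (generated from commercial CuI and MeLi) | [Li+].C[Cu-]C | starting material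
22 | Eschenmoser's salt (N,N-dimethylmethyleneiminium iodide) | C[N+](C)=C.[I-] | starting material
23 | lithium C3–C4 enolate of the cis-fused 5β-methyl decalin | C1=C([O-])CC[C@@H]2[C@@](C)(CC/C(C)=C/C(=O)OC(C)(C)C)[C@H](C)[C@@H](OC(C)=O)C[C@]12C.[Li+] | intermediate
24 | 4-(dimethylaminomethyl)-5β-methyl-3-ketone (Mannich base, C4 configuration undefined) | CN(C)CC1C(=O)CC[C@@H]2[C@@](C)(CC/C(C)=C/C(=O)OC(C)(C)C)[C@H](C)[C@@H](OC(C)=O)C[C@]12C | intermediate
25 | trimethylammonium iodide (methiodide) of 24 | C[N+](C)(C)CC1C(=O)CC[C@@H]2[C@@](C)(CC/C(C)=C/C(=O)OC(C)(C)C)[C@H](C)[C@@H](OC(C)=O)C[C@]12C.[I-] | intermediate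
26 | (5S,7S,8S,9R,10R) cis-fused 5β-methyl-4(18)-methylene-3-ketone, 7β-OAc, tert-butyl (E)-enoate | C=C1C(=O)CC[C@@H]2[C@@](C)(CC/C(C)=C/C(=O)OC(C)(C)C)[C@H](C)[C@@H](OC(C)=O)C[C@]12C | intermediate
27 | 3-(trimethylsilyloxy)-2,4(18)-diene of 26 | C=C1C(O[Si](C)(C)C)=CC[C@@H]2[C@@](C)(CC/C(C)=C/C(=O)OC(C)(C)C)[C@H](C)[C@@H](OC(C)=O)C[C@]12C | intermediate
28 | 2,3-epoxy-3-(trimethylsilyloxy) derivative of 27 (epoxide configuration undefined) | C=C1C2(O[Si](C)(C)C)OC2C[C@@H]3[C@@](C)(CC/C(C)=C/C(=O)OC(C)(C)C)[C@H](C)[C@@H](OC(C)=O)C[C@]13C | intermediate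
29 | 2-(trimethylsilyloxy)-4(18)-methylene-3-ketone (C2 undefined) | C=C1C(=O)C(O[Si](C)(C)C)C[C@@H]2[C@@](C)(CC/C(C)=C/C(=O)OC(C)(C)C)[C@H](C)[C@@H](OC(C)=O)C[C@]12C | intermediate
30 | 2-hydroxy-4(18)-methylene-3-ketone (C2 epimers) | C=C1C(=O)C(O)C[C@@H]2[C@@](C)(CC/C(C)=C/C(=O)OC(C)(C)C)[C@H](C)[C@@H](OC(C)=O)C[C@]12C | intermediate
31 | 4(18)-methylene-2,3-diketone | C=C1C(=O)C(=O)C[C@@H]2[C@@](C)(CC/C(C)=C/C(=O)OC(C)(C)C)[C@H](C)[C@@H](OC(C)=O)C[C@]12C | intermediate
32 | tert-butyl ester of the target (2-hydroxy-1-en-3-one diosphenol, 4(18)-methylene) | C=C1C(=O)C(O)=C[C@@H]2[C@@](C)(CC/C(C)=C/C(=O)OC(C)(C)C)[C@H](C)[C@@H](OC(C)=O)C[C@]12C | intermediate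
33 | CNP0192653.1, (5S,7S,8S,9R,10R)-7-acetoxy-2-hydroxy-3-oxo-cis-cleroda-1,4(18),13E-trien-15-oic acid | C=C1C(=O)C(O)=C[C@@H]2[C@@](C)(CC/C(C)=C/C(=O)O)[C@H](C)[C@@H](OC(C)=O)C[C@]12C | target

**Step count and risks**

Total step count: 16. Longest linear sequence: 16 steps (from 1).

Steps most likely to fail:

Step 12. The conjugate addition to the hindered β,β-disubstituted enone may be slow, and the copper-containing enolate may be protonated or equilibrate before it is aminomethylated, so that methylation and methylenation are not coupled cleanly. The fallback separates the two events. It sets out from 20: Me2CuLi is added in the presence of TMSCl (THF, −78 °C), which accelerates the 1,4-addition and traps the regiodefined enolate as the isolable C3–C4 silyl enol ether F1. F1 is then treated with Eschenmoser's salt in CH2Cl2 at rt (Mannich reaction of a silyl enol ether), which returns the route at Mannich base 24. Quaternisation and elimination to 26 follow as in step 12.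

Step 10. The phosphonate anion may also olefinate or deconjugate the C3 enone, and the basic medium may trigger vinylogous loss of the C7 oxygen. The fallback removes the competing carbonyl for the duration of the olefination. It sets out from 16: Luche reduction (NaBH4, CeCl3·7H2O, MeOH, −78 °C) reduces the conjugated C3 ketone selectively to the allylic alcohol F2 (C3 epimers), leaving the methyl ketone. Horner–Wadsworth–Emmons reaction with 17 on the only remaining carbonyl gives diol enoate F3. MnO2 (CH2Cl2, rt) then oxidises only the allylic C3 alcohol and returns the route at 18.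

Step 2. Ion-pair control may give insufficient enantio-induction, and the unactivated bromide may alkylate slowly while it eliminates to the vinyl dioxolane. The fallback replaces catalyst control by auxiliary control and the bromide by an enone acceptor. It sets out from 5: condensation with (R)-1-phenylethylamine (PhMe, TsOH cat., Dean–Stark) gives imine F4, which reacts through its more substituted secondary enamine with methyl vinyl ketone (THF, rt) in a deracemising Michael addition to give adduct imine F5. This enantiomer of the amine is the one expected to give the 9R centre by the usual topicity of the reaction. Hydrolysis (aq. AcOH) gives diketone F6. Selective dioxolanation of the unhindered side-chain ketone (1,2-bis(trimethylsilyloxy)ethane, TMSOTf cat., CH2Cl2, −78 °C), with the neopentyl C8 ketone left free, returns the route at 7.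

**Further compounds**

F1 | step 12 | 3-(trimethylsilyloxy)-3-ene of the cis-fused 5β-methyl decalin (silyl enol ether of the conjugate adduct) | C1=C(O[Si](C)(C)C)CC[C@@H]2[C@@](C)(CC/C(C)=C/C(=O)OC(C)(C)C)[C@H](C)[C@@H](OC(C)=O)C[C@]12C
F2 | step 10 | 3,7-dihydroxy-4-ene with 3-oxobutyl side chain (C3 epimers) | OC1CC[C@@H]2[C@@](C)(CCC(C)=O)[C@H](C)[C@@H](O)CC2=C1
F3 | step 10 | 3,7-dihydroxy-4-ene with tert-butyl (E)-enoate side chain (C3 epimers) | OC1CC[C@@H]2[C@@](C)(CC/C(C)=C/C(=O)OC(C)(C)C)[C@H](C)[C@@H](O)CC2=C1
F4 | step 2 | (R)-1-phenylethylamine imine of 5 | C[C@@H](N=C1CCc2cc(OC)ccc2C1C)c1ccccc1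
F5 | step 2 | (R)-1-phenylethylamine imine of (R)-6-methoxy-1-methyl-1-(3-oxobutyl)-2-tetralone | C[C@@H](N=C1CCc2cc(OC)ccc2[C@@]1(C)CCC(C)=O)c1ccccc1
F6 | step 2 | (R)-6-methoxy-1-methyl-1-(3-oxobutyl)-3,4-dihydronaphthalen-2(1H)-one | COc1ccc2c(c1)CCC(=O)[C@]2(C)CCC(C)=O
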